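**Retrosynthetic overview** (target numbering: C1 carbonyl, C2=C3, C4 carbinol, C5 quaternary carbinol, C1' side-chain carbinol)

1. Only one C–C bond is disconnected, C5–C1', leading back to cyclopent-2-en-1-one (1) and heptadecanal (2). Their adduct is allylic alcohol 3, whose (1'S) carbinol is the only stereocentre set during C–C bond formation.
2. Key disconnection: both ring C–O bonds of triol 4 (the later cis C4–OH and C5–OH) go back to the ring alkene of 3. One syn-dihydroxylation, steered by the (1'S) carbinol and a matched cinchona ligand, sets both ring stereocentres.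
3. Saturated ketone 4 is the precursor of the enone: through silyl enol ether 5 and silylated enone 6 it is dehydrogenated to the target 7. Only one α-carbon of 4 carries hydrogen, so the regiochemistry is fixed.
4. Rings: none is formed; the five-membered ring is bought as 1 and only functionalised.

Assumption: heptadecanal is taken as a purchasable catalogue compound.

**Step 1**
Reactants: 1 cyclopent-2-en-1-one; 2 heptadecanal
Product: 3 2-[(1S)-1-hydroxyheptadecyl]cyclopent-2-en-1-one
Conditions: 1 (3 equiv), PEt3 (1 equiv), 3,3'-bis[3,5-bis(trifluoromethyl)phenyl]-5,5',6,6',7,7',8,8'-octahydro-1,1'-bi-2-naphthol (10 mol%; the enantiomer that gives the S carbinol, assigned on the first run by Mosher ester analysis), THF, −10 °C, 48 h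
Reagents that add atoms: none
Why: Proposed new method: PEt3 adds to C3 of 1 to give a β-phosphonium enolate that is hydrogen-bonded to the chiral diol, this chiral ion pair attacks one face of the aldehyde in the aldol step (setting C1' as S) and E1cB loss of PEt3 restores the enone; the closest known reaction is the chiral-Brønsted-acid/trialkylphosphine Morita–Baylis–Hillman reaction of cyclohex-2-en-1-one with aliphatic aldehydes, which to my knowledge has not been demonstrated for the five-membered enone with an unbranched C17 aldehyde.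

**Step 2**
Reactants: 3 2-[(1S)-1-hydroxyheptadecyl]cyclopent-2-en-1-one
Product: 4 (2S,3S)-2,3-dihydroxy-2-[(1S)-1-hydroxyheptadecyl]cyclopentan-1-one
Conditions: K2OsO2(OH)4 (2 mol%), (DHQ)2PHAL (hydroquinine 1,4-phthalazinediyl diether, 5 mol%), NMO (1.5 equiv), t-BuOH/acetone/H2O 4:4:1, 0 °C to rt, 3 added over 6 h
Reagents that add atoms: N-methylmorpholine N-oxide (C[N+]1([O-])CCOCC1); water (O)
Why: Ligand-accelerated catalytic osmium syn-dihydroxylation (Upjohn/Sharpless type) adds both oxygens to one face of C2=C3, namely the face anti to the C1' oxygen in the rotamer with C1'–H eclipsing the alkene (Kishi's rule), which is also the face (DHQ)2PHAL selects by the Sharpless mnemonic (ring H south-east, side chain south-west), so the matched pair gives the cis-diol with C2 and C3 both S.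

**Step 3**
Reactants: 4 (2S,3S)-2,3-dihydroxy-2-[(1S)-1-hydroxyheptadecyl]cyclopentan-1-one
Product: 7 (4S,5S)-4,5-dihydroxy-5-[(1S)-1-hydroxyheptadecyl]cyclopent-2-en-1-one, via persilylated silyl enol ether 5 (not isolated), via tris-silylated enone 6 (not isolated)
Conditions: TMSOTf (4.5 equiv), Et3N (6 equiv), CH2Cl2, 0 °C, 1 h; pentane/cold aq NaHCO3 wash, concentrate; Pd(OAc)2 (1.1 equiv), MeCN/CH2Cl2 4:1, rt, 12 h; then 1 M HCl, THF, 0 °C, 30 min
Reagents that add atoms: none
Why: Only C5 of 4 can enolise, so TMSOTf/Et3N gives a single silyl enol ether while capping all three hydroxyls, Saegusa–Ito oxidation with Pd(OAc)2 (oxa-π-allyl palladium, then β-hydride elimination) introduces the enone double bond without touching the three stereocentres, and dilute acid cleaves the trimethylsilyl ethers.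

**Compound list**

1 | cyclopent-2-en-1-one | O=C1C=CCC1 | starting material
2 | heptadecanal | CCCCCCCCCCCCCCCCC=O | starting material
3 | 2-[(1S)-1-hydroxyheptadecyl]cyclopent-2-en-1-one | CCCCCCCCCCCCCCCC[C@H](O)C1=CCCC1=O | intermediate
4 | (2S,3S)-2,3-dihydroxy-2-[(1S)-1-hydroxyheptadecyl]cyclopentan-1-one | CCCCCCCCCCCCCCCC[C@H](O)[C@@]1(O)C(=O)CC[C@@H]1O | intermediate
5 | (4S,5S)-1,4,5-tris(trimethylsilyloxy)-5-[(1S)-1-(trimethylsilyloxy)heptadecyl]cyclopent-1-ene | CCCCCCCCCCCCCCCC[C@H](O[Si](C)(C)C)[C@@]1(O[Si](C)(C)C)C(O[Si](C)(C)C)=CC[C@@H]1O[Si](C)(C)C | intermediate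
6 | (4S,5S)-4,5-bis(trimethylsilyloxy)-5-[(1S)-1-(trimethylsilyloxy)heptadecyl]cyclopent-2-en-1-one | CCCCCCCCCCCCCCCC[C@H](O[Si](C)(C)C)[C@@]1(O[Si](C)(C)C)C(=O)C=C[C@@H]1O[Si](C)(C)C | intermediate
7 | (4S,5S)-4,5-dihydroxy-5-[(1S)-1-hydroxyheptadecyl]cyclopent-2-en-1-one | CCCCCCCCCCCCCCCC[C@H](O)[C@@]1(O)C(=O)C=C[C@@H]1O | target

**Total step count:** 3. Step 3 is a telescoped sequence of three operations in which 5 and 6 are not purified.
**Longest linear sequence:** 3.

**Steps most likely to fail**

Step 1 (the proposed new step). The risks are modest enantioselectivity with the flatter five-membered enolate and phosphine-induced Rauhut–Currier dimerisation of 1. Partial ee can be raised by recrystallising 3, and the matched step 2 further depletes the minor enantiomer. The fallback uses known chemistry only; it sets out from 2 and comes back at 3. Commercial 6-bromo-1,4-dioxaspiro[4.4]non-6-ene F1 is lithiated (n-BuLi, THF, −78 °C) and added to 2 to give racemic 1-(1,4-dioxaspiro[4.4]non-6-en-6-yl)heptadecan-1-ol F2. Dess–Martin periodinane oxidises this to 1-(1,4-dioxaspiro[4.4]non-6-en-6-yl)heptadecan-1-one F3. CBS reduction with (R)-2-methyl-CBS-oxazaborolidine and BH3·SMe2 (alkenyl as the large group) gives (1S)-1-(1,4-dioxaspiro[4.4]non-6-en-6-yl)heptadecan-1-ol F4. Oxalic acid in wet CH2Cl2 removes the ketal and delivers 3.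

Step 2. The risks are that the free hydroxyl, hydrogen-bonded to the ketone, populates a rotamer that erodes facial control, that osmylation of the electron-poor enone is slow, and that the product undergoes retro-aldol cleavage. The fallback sets out from 3 and comes back at 4, and puts stereocontrol entirely on a bulky silyl ether. TBSCl/imidazole in DMF gives 2-[(1S)-1-{[tert-butyl(dimethyl)silyl]oxy}heptadecyl]cyclopent-2-en-1-one F5. Ligand-free OsO4 (2 mol%)/NMO in acetone/H2O then adds anti to the silyloxy group to give (2R,3S)-2-[(1S)-1-{[tert-butyl(dimethyl)silyl]oxy}heptadecyl]-2,3-dihydroxycyclopentan-1-one F6. This has the same spatial arrangement as 4; the C2 descriptor changes only because the silyl group alters CIP priorities. HF·pyridine in THF at 0 °C releases 4.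

Step 3. The risks are incomplete palladium-mediated dehydrosilylation of the hindered enol ether and premature loss of trimethylsilyl groups. The fallback sets out from 5 and comes back at 6, replacing the palladium step by selenoxide elimination. PhSeCl (CH2Cl2, −78 °C) converts 5 into (2S,3S)-5-(phenylselanyl)-2,3-bis(trimethylsilyloxy)-2-[(1S)-1-(trimethylsilyloxy)heptadecyl]cyclopentan-1-one F7 as a mixture of C5 epimers. H2O2/pyridine in CH2Cl2 at 0 °C oxidises the selenide, and syn-elimination of the selenoxide gives 6, which is desilylated as in step 3.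

**Further compounds**

F1 | step 1 | 6-bromo-1,4-dioxaspiro[4.4]non-6-ene | BrC1=CCCC12OCCO2
F2 | step 1 | racemic 1-(1,4-dioxaspiro[4.4]non-6-en-6-yl)heptadecan-1-ol | CCCCCCCCCCCCCCCCC(O)C1=CCCC12OCCO2
F3 | step 1 | 1-(1,4-dioxaspiro[4.4]non-6-en-6-yl)heptadecan-1-one | CCCCCCCCCCCCCCCCC(=O)C1=CCCC12OCCO2
F4 | step 1 | (1S)-1-(1,4-dioxaspiro[4.4]non-6-en-6-yl)heptadecan-1-ol | CCCCCCCCCCCCCCCC[C@H](O)C1=CCCC12OCCO2
F5 | step 2 | 2-[(1S)-1-{[tert-butyl(dimethyl)silyl]oxy}heptadecyl]cyclopent-2-en-1-one | CCCCCCCCCCCCCCCC[C@H](O[Si](C)(C)C(C)(C)C)C1=CCCC1=O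
F6 | step 2 | (2R,3S)-2-[(1S)-1-{[tert-butyl(dimethyl)silyl]oxy}heptadecyl]-2,3-dihydroxycyclopentan-1-one | CCCCCCCCCCCCCCCC[C@H](O[Si](C)(C)C(C)(C)C)[C@@]1(O)C(=O)CC[C@@H]1O
F7 | step 3 | (2S,3S)-5-(phenylselanyl)-2,3-bis(trimethylsilyloxy)-2-[(1S)-1-(trimethylsilyloxy)heptadecyl]cyclopentan-1-one (C5 epimers) | CCCCCCCCCCCCCCCC[C@H](O[Si](C)(C)C)[C@@]1(O[Si](C)(C)C)C(=O)C([Se]c2ccccc2)C[C@@H]1O[Si](C)(C)C
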